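**Plan** (chain atoms are numbered C1, benzylic, to C14)
1. Retrosynthesis: the O-benzyl group and the O5-decanoyl group are removed first; the C4–C5 bond and the C3–H bond are then cut in one operation, which leads back to the benzyl ether of zingerone (guaiacol ring plus C1–C4) and two molecules of decanal (C5–C14 and the hydride donor).
2. Forward: zingerone is benzylated, a catalytic asymmetric aldol-Tishchenko reaction joins the ketone methyl carbon C4 to the decanal carbon C5 and reduces the C3 ketone in the same event, and methanolysis followed by hydrogenolysis gives the target; no ring is built, the arene is bought.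
3. Enabling feature: the 3,5-anti-diol across the C4 methylene group is a β-hydroxy ketone retron (C3 ketone carbon, C4 its methyl carbon, C5 an aldehyde carbon), and a hemiacetal on O5 can reach the C3 carbonyl group through a six-membered chair.
4. Stereochemistry: C5 (S) comes from the chiral lanthanum–lithium binaphthoxide catalyst, which selects one antipode of an aldolate that equilibrates by retro-aldol cleavage; C3 (S) comes from C5 by the chair hydride transfer (1,3-anti).

Key step: step 2

Assumption: the sense of induction of the binaphthoxide catalyst on an alkyl methyl ketone cannot be taken over from the aryl ketone series. The ligand is used as the enantiomer for which a pilot run, compared with a sample from the hydrogenation fallback given below, shows the (3S,5S) series.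

**Step 1**
Reactants: 1 zingerone, 4-(4-hydroxy-3-methoxyphenyl)butan-2-one
Product: 2 4-[4-(benzyloxy)-3-methoxyphenyl]butan-2-one
Conditions: BnBr (1.1 equiv), K2CO3 (1.5 equiv), acetone, reflux
Reagents that add atoms: benzyl bromide, BrCc1ccccc1
Why: Williamson ether synthesis, in which K2CO3 deprotonates only the phenol and not the ketone α-positions, so that O-benzylation should be clean and the acidic OH is masked before the basic key step.

**Step 2**
Reactants: 2 4-[4-(benzyloxy)-3-methoxyphenyl]butan-2-one (1.5 equiv, excess recovered); 3 decanal (2.0 equiv, two molecules enter each molecule of product)
Product: 6 (3S,5S)-1-[4-(benzyloxy)-3-methoxyphenyl]-3-hydroxytetradecan-5-yl decanoate, via aldolate 4 (not isolated), via hemiacetal alkoxide 5 (not isolated)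
Conditions: LaLi3[BINOLate]3 (10 mol%, from La(OiPr)3, n-BuLi and the BINOL antipode that gives the (3S,5S) ester), LiOSO2CF3 (30 mol%), THF, rt, 3 added by syringe pump over 12 h
Reagents that add atoms: none
Why: Proposed new method: a lithium binaphthoxide site of the trivalent-lanthanum complex should deprotonate the C4 methyl group of 2, the metal enolate should add reversibly to decanal to form the C4-C5 bond (aldolate 4), 4 should add to a second decanal (hemiacetal alkoxide 5), and 5 should pass its hemiacetal hydrogen as hydride to the C3 carbonyl carbon, which is irreversible and leaves the decanoyl group on O5. The closest known reaction type is the direct catalytic asymmetric aldol-Tishchenko reaction of aryl ketones with aromatic aldehydes under the same heterobimetallic catalyst (its hydride step is an Evans-Tishchenko reduction), and the new element is the substrate class, an unbranched alkyl methyl ketone with a linear enolizable aldehyde. No ring is closed in the product; the only cyclic array is the six-membered chair-like transition state of the hydride shift (hemiacetal C-H, O5, C5, C4, C3), in which the metal bridges the hemiacetal oxygen and the ketone oxygen. C3 is set from C5 by this chair, with the C5 nonyl group and the hemiacetal alkyl group equatorial, so that O3 ends up anti to O5, and C5 is set by the chiral binaphthoxide pocket, which passes only one of the two aldolate antipodes on to the hydride shift while retro-aldol cleavage keeps them in equilibrium (dynamic kinetic asymmetric transformation). The step needs enolization of 2 at the methyl and not at the C2 methylene group and crossed reaction over self-condensation of decanal; the first should follow from the smaller steric demand at C4 together with the reversibility of the aldol step, the second from slow addition of decanal to an excess of 2. All atoms of the three components end up in 6, so no coproduct is formed.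

**Step 3**
Reactants: 6 (3S,5S)-1-[4-(benzyloxy)-3-methoxyphenyl]-3-hydroxytetradecan-5-yl decanoate (together with any O3-decanoate formed by 1,3-acyl migration, which converges here)
Product: 7 (3S,5S)-1-[4-(benzyloxy)-3-methoxyphenyl]tetradecane-3,5-diol
Conditions: NaOMe (0.2 equiv), MeOH/THF, rt
Reagents that add atoms: none
Why: Base-catalysed transesterification (Zemplén-type methanolysis) should transfer the decanoyl group to methanol without touching either carbinol centre, the benzyl ether or the methyl ether.

**Step 4**
Reactants: 7 (3S,5S)-1-[4-(benzyloxy)-3-methoxyphenyl]tetradecane-3,5-diol
Product: 8 (3S,5S)-1-(4-hydroxy-3-methoxyphenyl)tetradecane-3,5-diol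
Conditions: H2 (1 atm), Pd/C (10 wt%), EtOH, rt
Reagents that add atoms: none
Why: Catalytic hydrogenolysis of the aryl benzyl ether should free the phenol, since the molecule holds no other group that is reducible under these conditions and the two secondary carbinol centres are not benzylic.

**Compound list**
1 | zingerone, 4-(4-hydroxy-3-methoxyphenyl)butan-2-one | CC(=O)CCc1ccc(O)c(OC)c1 | starting material
2 | 4-[4-(benzyloxy)-3-methoxyphenyl]butan-2-one | CC(=O)CCc1ccc(OCc2ccccc2)c(OC)c1 | intermediate
3 | decanal | CCCCCCCCCC=O | starting material
4 | (5S)-1-[4-(benzyloxy)-3-methoxyphenyl]-5-hydroxytetradecan-3-one, present as its metal alkoxide (aldolate) in equilibrium with its (5R) antipode; the (5S) form drawn is the one that reacts on | CCCCCCCCC[C@H](O)CC(=O)CCc1ccc(OCc2ccccc2)c(OC)c1 | intermediate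
5 | (5S)-1-[4-(benzyloxy)-3-methoxyphenyl]-5-[(1-hydroxydecyl)oxy]tetradecan-3-one, present as its metal alkoxide; the hemiacetal carbon is transient and left undefined | CCCCCCCCC[C@H](OC(O)CCCCCCCCC)CC(=O)CCc1ccc(OCc2ccccc2)c(OC)c1 | intermediate
6 | (3S,5S)-1-[4-(benzyloxy)-3-methoxyphenyl]-3-hydroxytetradecan-5-yl decanoate | CCCCCCCCC[C@H](OC(=O)CCCCCCCCC)C[C@@H](O)CCc1ccc(OCc2ccccc2)c(OC)c1 | intermediate
7 | (3S,5S)-1-[4-(benzyloxy)-3-methoxyphenyl]tetradecane-3,5-diol | CCCCCCCCC[C@H](O)C[C@@H](O)CCc1ccc(OCc2ccccc2)c(OC)c1 | intermediate
8 | (3S,5S)-1-(4-hydroxy-3-methoxyphenyl)tetradecane-3,5-diol | CCCCCCCCC[C@H](O)C[C@@H](O)CCc1ccc(O)c(OC)c1 | target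

Total step count: 4
Longest linear sequence: 4 steps (1 → 2 → 6 → 7 → 8)

**Steps most likely to fail**

Step 2. Self-condensation of decanal (its own aldol-Tishchenko trimerisation and plain Tishchenko dimerisation) may outrun the crossed reaction, enolization of 2 may occur at C2, and enantiofacial discrimination may be poor on a purely aliphatic ketone and aldehyde pair. The fallback uses known chemistry, sets out from 2 and still makes the C4–C5 bond, but at the diketone oxidation level. The kinetic lithium enolate of 2 (LiN(SiMe3)2, 2.1 equiv, THF, −78 °C, deprotonation at the methyl group) should be C-acylated by 1-decanoyl-1H-benzotriazole to give 1-[4-(benzyloxy)-3-methoxyphenyl]tetradecane-3,5-dione F1 (Claisen-type acylation). Hydrogenation of F1 with RuCl2[(S)-BINAP] (divalent ruthenium; H2 about 80 atm, MeOH, 50 °C) should then give the (3S,5S)-anti-diol directly, in the manner of the Noyori hydrogenation of 2,4-pentanedione. The first reduction is under catalyst control and the second under matched catalyst and hydroxyl direction, and the homogeneous ruthenium catalyst should leave the benzyl ether alone. The route is rejoined at 7, and this material also serves as the reference for the absolute configuration.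

Step 3. Transesterification may stall, because the lipophilic secondary ester dissolves poorly in methanol and acyl migration to O3 may leave a slowly reacting mixture. The fallback sets out from 6 and removes the acyl group by hydride reduction instead of alcoholysis: iBu2AlH (excess) in CH2Cl2 at −78 °C should give 7 and decan-1-ol. No new compound is made (F0) and the route is rejoined at 7.

Step 4. Hydrogenolysis on the heterogeneous catalyst may be slow or incomplete through strong adsorption of the long-chain diol or poisoning of the palladium surface. The fallback sets out from 7 and cleaves the ether by Lewis acid heterolysis instead of reduction: BCl3 (excess) with pentamethylbenzene as cation scavenger in CH2Cl2 at −78 °C, then MeOH quench, should take off the benzyl group selectively beside the methyl ether. No new compound is made (F0) and the route is rejoined at 8.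

**Further compounds**
F1 | step 2 | 1-[4-(benzyloxy)-3-methoxyphenyl]tetradecane-3,5-dione | CCCCCCCCCC(=O)CC(=O)CCc1ccc(OCc2ccccc2)c(OC)c1
F0 | step 3 | none | none
F0 | step 4 | none | none
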